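Readings and results stem from a simulated flask for substances that don't exist, noise included.

3 questions stand over this flask, and we answer them by following a molecule of J to its fork: it ends in G or goes another way.

- G at 20 h, in percent of the J charged
- the change that raises the amount of G at 20 h, in percent of the J charged most ("none" if none brings more than 2 percentage points) (beta / alpha / none)
- amount of G at 20 h, in percent of the J charged, after alpha

| flask | J | Z | remark | time | volume of the second phase over the first |
|---|---|---|---|---|---|
| Tuesday's | 0.17 M | 1.5 equiv | run made earlier |  |  |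
| Thursday's | 0.38 M | 1.5 equiv | run made earlier |  |  |
| Sunday's | 0.25 M | 0.75 equiv | run made earlier |  |  |
| flask | 0.25 M | 1.50 equiv |  | 20 h | 2.0 |

| run | time / h | G / % | J / % |
|---|---|---|---|
| Tuesday's | 0.667 | 0 | 85.3 |
| Tuesday's | 2.00 | 0.5 | 64.9 |
| Tuesday's | 3.00 | 2.7 | 54.4 |
| Tuesday's | 5.00 | 5.6 | 42.2 |
| Tuesday's | 8.00 | 7.3 | 30.2 |
| Tuesday's | 10.0 | 6.3 | 25.8 |
| Tuesday's | 12.0 | 8.1 | 24.5 |
| Thursday's | 0.667 | 2.3 | 72.4 |
| Thursday's | 2.00 | 6.0 | 46.1 |
| Thursday's | 3.00 | 6.2 | 33.3 |
| Thursday's | 5.00 | 10.2 | 24.2 |
| Thursday's | 8.00 | 10.7 | 15.9 |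
| Thursday's | 10.0 | 13.2 | 14.0 |
| Thursday's | 12.0 | 10.9 | 11.1 |
| Sunday's | 1.00 | 2.0 | 73.3 |
| Sunday's | 2.00 | 2.1 | 57.1 |
| Sunday's | 3.00 | 2.3 | 47.7 |
| Sunday's | 6.00 | 4.9 | 31.2 |
| Sunday's | 12.0 | 6.1 | 17.8 |

(standard deviation of a reading: 1 percentage point)

- in the second phase: Z; everything else is in the first
- charges count per volume of the first phase; a concentration in a rate is the amount of a species over the volume of its own phase; every rate counts per litre of the first phase
- what was read earlier has a scatter of 1 percentage point, one standard deviation
- the earlier runs hold the two phases in the same ratio of volumes as the flask asked about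

G is then the J gone times the fork share. Which of these must we know well? An error of 1 percentage point in the J left moves G by 0.11 points, but the same error in Tuesday's last G moves the share by 1.3 points. Time counts for little late in Tuesday's run: its G gains 0.8 points after 8.00 h, less than the scatter. The share reads 10.7 % on Tuesday's run and 12.3 % on Thursday's, with more J, a gap of 1.6 points against the 1.3 points of scatter on Tuesday's share by itself. Sunday's, with half the Z, reads 7.42 %, so Z is the setting to watch.

Our number is 11.5 %, the fork share, G formed over J gone (the integral selectivity). Sunday's straight line in reciprocal J, stretched to 20 h, leaves 11.5 %, so we commit to 10.2 % of G. In these readings, the runs with twice the Z show a mean share above Sunday's by a factor 1.55, though their charges of J also differ from Sunday's; the same factor gives our 15.8 % after alpha. No run varies the transfer, so we choose alpha.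

The forecast stands higher: 12.3 %, alpha, 23 %, holding that “G fits first order in J and in Z”.

The flask gives 10.4 %. Alpha adds 9.1 points and beta 2.6 points, so the choice is alpha, with 19.5 % after it.

    L → Q (k = 1.30 h⁻¹)
    L ⇌ Z, rate k2*([L] - [Z]/K2) per volume of the first phase (partition coefficient = 0.330, kL = 0.110 h⁻¹)
    J + L → G (k = 1.10 M⁻¹ h⁻¹)
    2 J → X (k = 0.710 M⁻¹ h⁻¹)

The flask's fork share comes to 11.7 %. The largest single effect holding it down, though not the whole story, is the step from L to Q: with that step struck out, G stands at 38.5 % instead of 10.4 %. In the flask at 20.0 h, L goes to Q 43 times as fast as into G. The neighbour charged with 0.42 M of J keeps 6.4 % of it at 20.0 h, so Thursday's share gives 11.5 %, and that neighbour holds 12.5 %.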